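In a one-step world L turns into Z and the story ends; here Z is consumed in turn, and J pays for that loss.

    L + E ⇌ L.E, settled at all times (K1 = 39 M⁻¹)
    L → G (k2 = 4.79 × 10⁻⁶ s⁻¹)
    L + Q → Q + Z (k3 = 4.02 M⁻¹ s⁻¹)
    J + E + Z → E + X (k4 = 32.6 M⁻² s⁻¹)

| setting | ochre | amber | blue | green |
|---|---|---|---|---|
| L | 0.10 M (fed, over 20.0 min) | 0.10 M | 0.10 M | 0.10 M |
| J | 0.110 M | 0.110 M | 0.110 M | 0.110 M |
| Q | 8.9 mM | 8.9 mM | 8.9 mM | 8.9 mM |
| E | 1.0 mM | 1.0 mM | 1.0 mM | 1.0 mM |
| time | 25 min |  |  | 25 min |
| remark | all but L at the start; L goes in evenly over 20.0 min, the run ends at 25 min | a single well-mixed tank run continuously and read at steady state, 75.0 min in it on average | one stirred flow tank at steady state, fed with the mixture as stated, mean residence time 25 min | everything together in a closed stirred flask, run for 25 min |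

- the stated concentrations are those of everything mixed, before any reaction; amounts are the same in each set-up
- the feed brings no volume worth counting
- run time (ochre): 25 min

1. the set-up with the highest amount of Z at the outlet or at the end, in percent of the L put in ("none" if the first two lie within 2 percentage points) (ochre / amber / blue / green / none)
2. amount of Z at the outlet or at the end, in percent of the L put in, ochre
3. amount of Z at the outlet or at the end, in percent of the L put in, amber
4. amount of Z at the outlet or at the end, in percent of the L put in, blue
5. amount of Z at the outlet or at the end, in percent of the L put in, green

Two chemists agree on the opening. Q turns L over with a lifetime of about 28.0 s, much shorter than the 25 min of the green flask, so Z appears early. They part over what removes it.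

The first chemist treats the loss of Z as pseudo-first-order, with [J] and [E] held as charged. The half-life of Z is then 3.2 min, short against the 25 min run, so on this view the green flask keeps 0.461 % of its L as Z.

The second chemist counts J. L is the limiting reagent, and the surplus of J over L, 0.0100 M, is what J falls towards. Every X costs one J and one Z, and every Z came from one L, so once L has turned over, [J] stands at the surplus plus [Z]. As Z falls, the half-life therefore stretches towards 35.4 min, longer than the first chemist's figure.

My own reckoning takes the blue tank, with all of E free. The balance on Z says that the share surviving is one over one plus k4[E][J] times the residence time. With [J] as charged, this share is 15.7 %. Putting that back, with [J] as the surplus plus [Z], gives 44.3 %. The answer swings, so I put in the mean of the two and get 33.8 %, and one more round gives 31.8 %. I commit to about 32.8 %.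

The forecast sides with the second chemist. Its ground for green is “Second-order decay with J − Z = 0.01 M”. It names blue as best, with 26.4 % for ochre, 19 % for amber, 32.4 % for blue and 13.1 % for green. Its blue value lies slightly below mine.

The simulation gives blue as best: ochre 26.5 %, amber 19.0 %, blue 32.4 %, green 13.1 %. The first chemist's 0.461 % for green falls short of this; that clock takes [J] as charged, so its region is a flask where [J] stays near the charge, and here the charge of L is 90.9 % of the charge of J. In the blue tank [J] reads 0.0443 M, while the surplus, [Z] and the 0.00183 M of L add up to 0.0443 M, a sum that leaves out L.E and G. For amber, at 75.0 min, the same rounds starting from blue's [Z] give 13.8 %, then 22.2 %, and their mean put back gives 19.6 %; the amber tank reads 19.0 %.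

(Its constants are those of an exercise.)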